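Follow the links, the product, counted in percent of the first end groups charged, through these flasks:

| setting | alpha | epsilon | winter | spring | midnight | summer | noon |
|---|---|---|---|---|---|---|---|
| first end groups | 0.0029 M | 0.022 M | 0.010 M | 0.0025 M | 0.020 M | 0.015 M | 0.0030 M |
| second end groups | 1 equiv | 1 equiv | 1.00 equiv | 1.00 equiv | 1.00 equiv | 1.00 equiv | 1.00 equiv |
| remark | run made earlier | run made earlier |  |  |  |  |  |
| time |  |  | 5.0 min | 5.0 min | 5.0 min | 5.0 min | 5.0 min |

* all flasks from highest to lowest amount of links, in percent of the first end groups charged, at 5.0 min (winter / spring / midnight / summer / noon)
* the amount of links, in percent of the first end groups charged of the flask you put first, at 5.0 min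
* the amount of links, in percent of the first end groups charged of the flask you put last, at 5.0 min



Begin with the dilute run; its readings, like those of the concentrated run, scatter with a standard deviation of 0.5 percentage points:

alpha run (percent of the first end groups charged)

| time / min | links / % | first end groups / % |
|---|---|---|
| 0.417 | 4.8 | 95.7 |
| 1.00 | 10.3 | 88.8 |
| 2.00 | 18.3 | 81.1 |
| 5.00 | 34.7 | 64.6 |

At 5.00 min, alpha's links and first end groups add up to 99.3%, so the missing part is a small correction. But the concentrated run differs:

epsilon run (percent of the first end groups charged)

| time / min | links / % | first end groups / % |
|---|---|---|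
| 1.33 | 45.4 | 49.8 |
| 2.50 | 45.7 | 38.5 |
| 4.00 | 42.7 | 31.8 |
| 5.00 | 39.4 | 29.0 |

At 5.00 min, epsilon's sum is 68.4%, and its links fall after 2.50 min, so a loss has grown large there. Suppose that each step is two partners meeting (bimolecular). With equal charges of both end groups, the percent of links then depends on starting concentration times time. For winter this product is 0.0500 M·min: call it the dose, D.

Now place the flasks on the runs by D. Spring, at 0.0125 M·min, and noon, at 0.0150 M·min, lie on either side of alpha's 0.0145 M·min, where links read 34.7%, so put noon above spring. Summer, at 0.0750 M·min, and midnight, at 0.100 M·min, lie on either side of epsilon's 0.0880 M·min, where links read 42.7%, so put summer above midnight. Winter's dose lies between epsilon's 0.0293 M·min and 0.0550 M·min, where links read 45.4% and 45.7%, more than the 42.7% beside summer and midnight, so put winter first and the two dilute flasks, near alpha's 34.7%, last.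

The forecast, on the supposition that “every step is bimolecular”, gave winter > summer > midnight > noon > spring, with 46% for the first flask and 31.5% for the last.

The flasks give winter > summer > midnight > noon > spring, with 47.1% and 31.6%.

    links + released group → side product (k = 0.272 M⁻¹ s⁻¹)
    first end groups + second end groups ⇌ links + released group (K = 2.67, k = 0.658 M⁻¹ s⁻¹)

Both steps are indeed two partners meeting. Now take the dose to a second case and leave winter until 12 min. Epsilon's last reading stands at a dose of 0.110 M·min, where links read 39.4%. Winter's dose grows from 0.0500 M·min to 0.120 M·min, which is above epsilon's. So reckon on fewer links than that reading. Winter at 12.0 min holds 37.9% links, and its side product stands at 33.7%.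

The earlier runs and the new flask come from a simulation for an exercise, noise included.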